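**Retrosynthetic overview**

- Feature: the benzene ring is para-disubstituted, with the C–OH carbon and the carbon bearing the 3-(docosanoyloxy)propyl chain 1,4 across the ring. This ring is treated as an oxidised 4-substituted cyclohex-2-enone (ketone carbon = future C–OH, C4 = chain-bearing carbon).
- Target ⇒ 3-(4-oxocyclohex-2-en-1-yl)propyl docosanoate by retro-dehydrogenation; aromatisation is the last forward step.
- The cyclohexenone (the only ring made) ⇒ 5-oxopentyl docosanoate + methyl vinyl ketone. Retro-aldol condensation opens the ring C=C (aldehyde carbon / ketone methyl), and retro-Michael cuts the bond between the aldehyde α-carbon and the vinyl terminus.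
- 5-Oxopentyl docosanoate ⇒ 5-hydroxypentyl docosanoate ⇒ docosanoic acid + pentane-1,5-diol (alcohol oxidation, mono-esterification).

Key step: step 3

Remark: the target has no stereogenic centre, so it is a single achiral compound and no enantiocontrol is needed. The one ring stereocentre created in the annulation is formed racemic and is removed on aromatisation.

**Route**

Step 1
Reactants: 1 docosanoic acid; 2 pentane-1,5-diol (5 equiv)
Product: 3 5-hydroxypentyl docosanoate
Conditions: DIC (1.1 equiv), DMAP (0.1 equiv), CH2Cl2–THF, rt
Reagents that add atoms: none
Why: Steglich esterification (carbodiimide activation with DMAP as acyl-transfer catalyst) acylates one primary hydroxyl, the fivefold excess of the symmetrical diol statistically suppresses the diester, and the excess diol is removed by aqueous washing.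

Step 2
Reactants: 3 5-hydroxypentyl docosanoate
Product: 4 5-oxopentyl docosanoate
Conditions: TEMPO (0.1 equiv), PhI(OAc)2 (1.1 equiv), CH2Cl2, rt
Reagents that add atoms: none
Why: TEMPO/(diacetoxyiodo)benzene oxidation of a primary alcohol should stop cleanly at the aldehyde in anhydrous CH2Cl2, leaves the ester untouched, and runs at room temperature where the waxy substrate stays dissolved.

Step 3
Reactants: 4 5-oxopentyl docosanoate; 5 methyl vinyl ketone (1.5 equiv)
Product: 9 3-(4-oxocyclohex-2-en-1-yl)propyl docosanoate (racemic), via diethylamino enamine 6 (not isolated), via Michael keto-aldehyde 7 (not isolated), via aldol ketol 8 (not isolated)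
Conditions: Et2NH (0.3 equiv), MVK (added slowly), THF, rt; evaporate; then TsOH·H2O (0.1 equiv), PhMe, reflux, Dean–Stark
Reagents that add atoms: none
Why: Diethylamine condenses with aldehyde 4 to the nucleophilic enamine 6, whose β-carbon (the former aldehyde α-carbon) adds to the terminal carbon of methyl vinyl ketone, and hydrolysis of the adduct by the water set free returns the amine and gives the 1,5-keto-aldehyde 7; this is the amine-catalysed (Stork-type) Michael addition of an unbranched aldehyde to a vinyl ketone, the first half of a Robinson-type annulation. In the acid stage the enol of the methyl ketone attacks the protonated aldehyde to give ketol 8, which loses water to the conjugated enone 9. The six-membered carbocycle closes in a 6-(enolendo)-exo-trig aldol, and the alternative enolisations of 7 could only give four-membered rings, so the ketone oxygen necessarily ends up 1,4 to the chain-bearing carbon. The single ring stereocentre (C1 of the cyclohexenyl unit) is set without control by the achiral catalyst and is racemic, which does not matter because it becomes an sp2 carbon in step 4. The step needs chemoselectivity for mono-Michael addition over aldehyde self-aldol and enone oligomerisation; this should be secured by slow addition of the enone, by the reluctance of the α-branched adduct 7 to form a second enamine with the acyclic amine, and by the absence of any base or nucleophile that could attack the remote ester.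

Step 4
Reactants: 9 3-(4-oxocyclohex-2-en-1-yl)propyl docosanoate (racemic)
Product: 11 3-(4-hydroxyphenyl)propyl docosanoate, via cyclohexadienone 10 (not isolated)
Conditions: Pd(TFA)2 (5 mol%), 2-(dimethylamino)pyridine (10 mol%), TsOH·H2O (20 mol%), O2 (1 atm), DMSO, 80 °C
Reagents that add atoms: none
Why: Palladium(II)-catalysed aerobic dehydrogenation (α-palladation, then β-hydride elimination) should convert the enone into the cross-conjugated dienone 10, which tautomerises irreversibly to the phenol, with O2 reoxidising palladium and water as the only by-product; the ester is a spectator.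

**Compound list**

1 | docosanoic acid | CCCCCCCCCCCCCCCCCCCCCC(=O)O | starting material
2 | pentane-1,5-diol | OCCCCCO | starting material
3 | 5-hydroxypentyl docosanoate | CCCCCCCCCCCCCCCCCCCCCC(=O)OCCCCCO | intermediate
4 | 5-oxopentyl docosanoate | CCCCCCCCCCCCCCCCCCCCCC(=O)OCCCCC=O | intermediate
5 | methyl vinyl ketone (but-3-en-2-one) | CC(=O)C=C | starting material
6 | (E)-5-(diethylamino)pent-4-en-1-yl docosanoate | CCCCCCCCCCCCCCCCCCCCCC(=O)OCCC/C=C/N(CC)CC | intermediate
7 | 4-formyl-7-oxooctyl docosanoate (racemic) | CCCCCCCCCCCCCCCCCCCCCC(=O)OCCCC(C=O)CCC(C)=O | intermediate
8 | 3-(2-hydroxy-4-oxocyclohexyl)propyl docosanoate (racemic, diastereomer mixture) | CCCCCCCCCCCCCCCCCCCCCC(=O)OCCCC1CCC(=O)CC1O | intermediate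
9 | 3-(4-oxocyclohex-2-en-1-yl)propyl docosanoate (racemic) | CCCCCCCCCCCCCCCCCCCCCC(=O)OCCCC1CCC(=O)C=C1 | intermediate
10 | 3-(4-oxocyclohexa-2,5-dien-1-yl)propyl docosanoate | CCCCCCCCCCCCCCCCCCCCCC(=O)OCCCC1C=CC(=O)C=C1 | intermediate
11 | 3-(4-hydroxyphenyl)propyl docosanoate | CCCCCCCCCCCCCCCCCCCCCC(=O)OCCCc1ccc(O)cc1 | target

**Step count**

Total steps: 4. Longest linear sequence: 4 (1 → 3 → 4 → 9 → 11).

**Steps most likely to fail**

Step 3 (annulation). Self-aldol condensation of the unbranched aldehyde, oligomerisation of the enone and a second conjugate addition may compete with the wanted mono-Michael addition, and the acid stage may stop before dehydration is complete. Fallback, from 4: condensation with pyrrolidine (1.1 equiv, 4 Å sieves, toluene, rt) gives the preformed enamine (E)-5-(pyrrolidin-1-yl)pent-4-en-1-yl docosanoate F1. This is used stoichiometrically in a classical Stork reaction with methyl vinyl ketone (toluene, 0 °C to rt). Buffered hydrolysis (aqueous AcOH/NaOAc) then releases pyrrolidine and the keto-aldehyde, so the route is rejoined at 7, which is closed to 9 by the acid stage of step 3.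

Step 4 (aromatisation). The dehydrogenation may stall through catalyst aggregation to palladium black, or through poor solubility of the long-chain substrate in DMSO, leaving unreacted enone. Fallback, from 9: soft enolisation (TMSOTf, Et3N, CH2Cl2, 0 °C) gives the cross-conjugated silyl dienol ether 3-[4-(trimethylsilyloxy)cyclohexa-2,4-dien-1-yl]propyl docosanoate F2. Oxidation of this with DDQ (CH2Cl2, rt) by hydride abstraction and desilylation gives the dienone, so the route is rejoined at 10, which tautomerises to 11 on work-up.

Step 1 (mono-esterification). Over-acylation to the diester and rearrangement of the activated acid to an N-acylurea may erode the amount of monoester, and the waxy product may be hard to separate from these. Fallback, from 1: the same DIC/DMAP esterification with commercial hex-5-en-1-ol (C=CCCCCO), which has only one hydroxyl, gives hex-5-en-1-yl docosanoate F3. Lemieux–Johnson cleavage of the terminal alkene (OsO4 cat., NaIO4, 2,6-lutidine, dioxane–water, rt) then removes the terminal carbon as formaldehyde and gives the aldehyde directly. The route is rejoined at 4, bypassing 3 and step 2.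

**Further compounds**

F1 | step 3 | (E)-5-(pyrrolidin-1-yl)pent-4-en-1-yl docosanoate | CCCCCCCCCCCCCCCCCCCCCC(=O)OCCC/C=C/N1CCCC1
F2 | step 4 | 3-[4-(trimethylsilyloxy)cyclohexa-2,4-dien-1-yl]propyl docosanoate (racemic) | CCCCCCCCCCCCCCCCCCCCCC(=O)OCCCC1CC=C(O[Si](C)(C)C)C=C1
F3 | step 1 | hex-5-en-1-yl docosanoate | CCCCCCCCCCCCCCCCCCCCCC(=O)OCCCCC=C
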